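The route rests on cutting ring A away from a ready-made ring C. A 2-aryl-3-benzyloxy-5-bromo-4-pyranone, already carrying ring B with its 3'-benzyl ether and the 4'-sulfate masked as a 2,2,2-trichloroethyl ester, takes up a 1-methoxy-1,3-bis(silyloxy)butadiene across its brominated C=C. The C4a–C5 and C8–C8a bonds form in one operation, and loss of methanol and HBr gives the aromatic 5,7-diol. The step exploits the 1,3-relation of O5 and O7 on ring A, with C5 bonded to C4a, which maps exactly onto the two oxygen-bearing carbons of the diene. One transfer hydrogenolysis then removes both benzyl ethers and the trichloroethyl group.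

Key step: step 11

Assumption: the target is taken as the free hydrogen sulfate that is drawn. It is released from its ammonium salt on a cold acidic resin and should be kept cold, because aryl hydrogen sulfates hydrolyse under their own acidity.

Remark on numbering: pyranone numbering (O1, C2 to C6) is used for ring C before the annulation and flavone numbering (C4a, C5 to C8, C8a, primed ring B) after it. Pyranone C5 becomes C4a and pyranone C6 becomes C8a.

Step 1
Reactants: 1 3-hydroxy-4H-pyran-4-one
Product: 2 3-hydroxy-2-iodo-4H-pyran-4-one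
Conditions: NIS (1.05 equiv), MeCN, 0 °C → rt, dark
Reagents that add atoms: N-iodosuccinimide, O=C1CCC(=O)N1I
Why: Electrophilic iodination (enol halogenation) of the hydroxypyranone should go to C2, the carbon ortho to the enolic hydroxyl, where kojic and pyromeconic acids are known to take halogens and Mannich electrophiles, while C5 and C6 lack this activation.

Step 2
Reactants: 2 3-hydroxy-2-iodo-4H-pyran-4-one
Product: 3 3-(benzyloxy)-2-iodo-4H-pyran-4-one
Conditions: BnBr, K2CO3, DMF, rt
Reagents that add atoms: benzyl bromide, BrCc1ccccc1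
Why: Williamson ether synthesis on the acidic enol oxygen, as routinely done for maltol and kojic acid, with carbonate at room temperature too mild to displace the C2 iodide.

Step 3
Reactants: 3 3-(benzyloxy)-2-iodo-4H-pyran-4-one
Product: 5 3-(benzyloxy)-5-bromo-2-iodo-4H-pyran-4-one, via dibromide 4 (not isolated)
Conditions: Br2 (1.05 equiv), CH2Cl2, 0 °C; then Et3N, 0 °C → rt
Reagents that add atoms: bromine, BrBr
Why: Bromination of the enone by addition–elimination, the standard way to 3-bromochromones and 3-bromo-4-pyranones: bromine should add to the less substituted, enol-ether-like C5=C6 bond to give 4, and Et3N removes the acidic C5 hydrogen with loss of the C6 bromide, whereas the tetrasubstituted C2=C3 bond is hindered.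

Step 4
Reactants: 6 2-(benzyloxy)phenol
Product: 7 2-(benzyloxy)-4-bromophenol
Conditions: NBS (1.0 equiv), MeCN, 0 °C
Reagents that add atoms: N-bromosuccinimide, O=C1CCC(=O)N1Br
Why: Electrophilic aromatic bromination should go para to the free hydroxyl, the stronger donor, as it does with guaiacol, and one equivalent of NBS at low temperature limits dibromination.

Step 5
Reactants: 7 2-(benzyloxy)-4-bromophenol
Product: 8 2-(benzyloxy)-4-(4,4,5,5-tetramethyl-1,3,2-dioxaborolan-2-yl)phenol
Conditions: B2pin2, Pd(dppf)Cl2 (3 mol %), KOAc, 1,4-dioxane, 90 °C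
Reagents that add atoms: bis(pinacolato)diboron, CC1(C)OB(B2OC(C)(C)C(C)(C)O2)OC1(C)C
Why: Miyaura borylation of the aryl bromide with KOAc as base tolerates the free phenol and the benzyl ether.

Step 6
Reactants: 5 3-(benzyloxy)-5-bromo-2-iodo-4H-pyran-4-one; 8 2-(benzyloxy)-4-(4,4,5,5-tetramethyl-1,3,2-dioxaborolan-2-yl)phenol
Product: 9 3-(benzyloxy)-2-[3-(benzyloxy)-4-hydroxyphenyl]-5-bromo-4H-pyran-4-one
Conditions: Pd(PPh3)4 (3 mol %), K3PO4, 1,4-dioxane/H2O (10:1), 50 °C
Reagents that add atoms: none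
Why: Suzuki–Miyaura coupling in which zerovalent palladium should insert into the C2–iodine bond, the weaker carbon–halogen bond and the one on the electron-poor β-carbon of the vinylogous ester, well before the C5–bromine bond, while hydroxyphenylboronates couple without protection and the mild phosphate base spares the pyranone.

Step 7
Reactants: 10 2,2,2-trichloroethanol
Product: 11 2,2,2-trichloroethyl chlorosulfate
Conditions: SO2Cl2 (1.0 equiv), pyridine, Et2O, −78 °C → rt
Reagents that add atoms: sulfuryl chloride, O=S(=O)(Cl)Cl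
Why: Sulfonylation of the alcohol oxygen by sulfuryl chloride with displacement of one chloride, stopped at the chlorosulfate by low temperature and one equivalent of the electron-poor alcohol.

Step 8
Reactants: 9 3-(benzyloxy)-2-[3-(benzyloxy)-4-hydroxyphenyl]-5-bromo-4H-pyran-4-one; 11 2,2,2-trichloroethyl chlorosulfate
Product: 12 2-(benzyloxy)-4-[3-(benzyloxy)-5-bromo-4-oxo-4H-pyran-2-yl]phenyl 2,2,2-trichloroethyl sulfate
Conditions: Et3N, DMAP, THF, 0 °C → rt
Reagents that add atoms: none
Why: Sulfuryl transfer (O-sulfonylation) to the only hydroxyl, the phenol, catalysed by DMAP, is the standard entry to aryl trichloroethyl sulfate diesters and touches neither the vinyl bromide nor the benzyl ethers.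

Step 9
Reactants: 13 methyl acetoacetate
Product: 14 methyl (2E)-3-(trimethylsilyloxy)but-2-enoate
Conditions: TMSCl, Et3N, hexane, rt
Reagents that add atoms: chlorotrimethylsilane, C[Si](C)(C)Cl
Why: O-Silylation of the β-keto ester enol at the ketone oxygen (silyl enol ether formation) under amine base is the usual first stage towards bis(silyloxy)dienes, and the E isomer expected as the major one and any Z isomer converge in the next step.

Step 10
Reactants: 14 methyl (2E)-3-(trimethylsilyloxy)but-2-enoate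
Product: 16 (1Z)-1-methoxy-1,3-bis(trimethylsilyloxy)buta-1,3-diene, via lithium dienolate 15 (not isolated)
Conditions: LiN(i-Pr)2, THF, −78 °C; then TMSCl, −78 → 0 °C
Reagents that add atoms: chlorotrimethylsilane, C[Si](C)(C)Cl
Why: Kinetic γ-deprotonation of the vinylogous ester by the hindered amide gives dienolate 15, which is trapped on oxygen by the hard silyl chloride (silyl ketene acetal formation) to give the diene.

Step 11
Reactants: 12 2-(benzyloxy)-4-[3-(benzyloxy)-5-bromo-4-oxo-4H-pyran-2-yl]phenyl 2,2,2-trichloroethyl sulfate; 16 (1Z)-1-methoxy-1,3-bis(trimethylsilyloxy)buta-1,3-diene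
Product: 20 3,3'-di-O-benzylquercetin 4'-(2,2,2-trichloroethyl sulfate), via cis-fused bromo cycloadduct 17 (not isolated), via bromo dihydroarene 18 (not isolated), via bis-silyl ether 19 (not isolated)
Conditions: 16 (3 equiv), PhMe, 85 °C, sealed tube; then TMSOTf (1.2 equiv), i-Pr2NEt, CH2Cl2, 0 °C → rt; then 1 M HCl, THF, rt
Reagents that add atoms: none
Why: Proposed new method: diene 16 should add to the bromine-bearing C5=C6 bond of pyranone 12 in a normal-demand, strongly asynchronous [4+2] cycloaddition (at the limit a Michael addition followed by closure of the bromo enolate onto the silyl oxocarbenium carbon), its nucleophilic CH2 terminus bonding to C6 next to O1 (future C8a) and its ketene acetal carbon to the brominated C5 (future C4a). Ring A is closed in this way as a six-membered carbocycle, four carbons from the diene and two from ring C, with both bonds made on one face so that adduct 17 is cis-fused. TMSOTf and i-Pr2NEt should then ionise the mixed methyl silyl ketal at C5 and remove a C8 proton (the known ketal to enol ether conversion) to give 18, whose syn loss of HBr across C4a–C8a is driven by formation of the benzene ring and gives 19, and dilute acid frees the two phenols. The closest known chemistry is the cycloaddition of 1,3-dioxygenated dienes to bromoquinones and to 3-substituted chromones with aromatisation by elimination, which has not been shown for a 3-bromo-4-pyranone; the sequence is kept silylated and free of strong base until the arene exists so that ring C cannot open by retro-oxa-Michael reaction and the trichloroethyl sulfate is not attacked. The stereocentres of 17 (C4a, C5, C8a) are transient and all become sp2, so nothing has to be controlled there. The step needs site and orientation selectivity: bromine lowers the LUMO of the only disubstituted C=C (C2=C3 is tetrasubstituted and shielded by ring B and the benzyloxy group), and the match of the diene CH2 with the enone β-carbon places O5 beside C4a and O7 para to it.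

Step 12
Reactants: 20 3,3'-di-O-benzylquercetin 4'-(2,2,2-trichloroethyl sulfate)
Product: 22 quercetin 4'-(hydrogen sulfate), via ammonium salt 21 (not isolated)
Conditions: Pd/C (10 %), HCO2NH4, MeOH/THF, rt; then sulfonic acid cation-exchange resin (H+ form), H2O, 0 °C; freeze-drying
Reagents that add atoms: none
Why: Catalytic transfer hydrogenolysis should cleave the two benzyl ethers, and the trichloroethyl ester is lost by reductive carbon–chlorine cleavage with β-elimination of the aryl sulfate monoanion, which like the tetrasubstituted chromone C2=C3 bond is inert to these conditions; cation exchange of salt 21 then gives the acid.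

Compound list

1 | 3-hydroxy-4H-pyran-4-one (pyromeconic acid) | O=c1ccocc1O | starting material
2 | 3-hydroxy-2-iodo-4H-pyran-4-one | O=c1ccoc(I)c1O | intermediate
3 | 3-(benzyloxy)-2-iodo-4H-pyran-4-one | O=c1ccoc(I)c1OCc1ccccc1 | intermediate
4 | 5-(benzyloxy)-2,3-dibromo-6-iodo-2,3-dihydro-4H-pyran-4-one (dibromide of 3, racemic diastereomer mixture, formed in the flask) | O=C1C(OCc2ccccc2)=C(I)OC(Br)C1Br | intermediate
5 | 3-(benzyloxy)-5-bromo-2-iodo-4H-pyran-4-one | O=c1c(Br)coc(I)c1OCc1ccccc1 | intermediate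
6 | 2-(benzyloxy)phenol | Oc1ccccc1OCc1ccccc1 | starting material
7 | 2-(benzyloxy)-4-bromophenol | Oc1ccc(Br)cc1OCc1ccccc1 | intermediate
8 | 2-(benzyloxy)-4-(4,4,5,5-tetramethyl-1,3,2-dioxaborolan-2-yl)phenol | CC1(C)OB(c2ccc(O)c(OCc3ccccc3)c2)OC1(C)C | intermediate
9 | 3-(benzyloxy)-2-[3-(benzyloxy)-4-hydroxyphenyl]-5-bromo-4H-pyran-4-one | O=c1c(Br)coc(-c2ccc(O)c(OCc3ccccc3)c2)c1OCc1ccccc1 | intermediate
10 | 2,2,2-trichloroethanol | OCC(Cl)(Cl)Cl | starting material
11 | 2,2,2-trichloroethyl chlorosulfate | O=S(=O)(Cl)OCC(Cl)(Cl)Cl | intermediate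
12 | 2-(benzyloxy)-4-[3-(benzyloxy)-5-bromo-4-oxo-4H-pyran-2-yl]phenyl 2,2,2-trichloroethyl sulfate | O=c1c(Br)coc(-c2ccc(OS(=O)(=O)OCC(Cl)(Cl)Cl)c(OCc3ccccc3)c2)c1OCc1ccccc1 | intermediate
13 | methyl acetoacetate | CC(=O)CC(=O)OC | starting material
14 | methyl (2E)-3-(trimethylsilyloxy)but-2-enoate | COC(=O)/C=C(\C)O[Si](C)(C)C | intermediate
15 | lithium (1E)-1-methoxy-3-(trimethylsilyloxy)buta-1,3-dien-1-olate (formed in the flask) | CO/C(O[Li])=C/C(=C)O[Si](C)(C)C | intermediate
16 | (1Z)-1-methoxy-1,3-bis(trimethylsilyloxy)buta-1,3-diene | CO/C(O[Si](C)(C)C)=C/C(=C)O[Si](C)(C)C | intermediate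
17 | 2-(benzyloxy)-4-[3-(benzyloxy)-4a-bromo-5-methoxy-4-oxo-5,7-bis(trimethylsilyloxy)-4a,5,8,8a-tetrahydro-4H-chromen-2-yl]phenyl 2,2,2-trichloroethyl sulfate (racemic, cis-fused: Br at C4a and H at C8a on the same face, both C5 epimers, formed in the flask) | O=C1C(OCc2ccccc2)=C(c2ccc(OS(=O)(=O)OCC(Cl)(Cl)Cl)c(OCc3ccccc3)c2)O[C@@H]2CC(O[Si](C)(C)C)=CC(OC)(O[Si](C)(C)C)[C@]12Br | intermediate
18 | 2-(benzyloxy)-4-[3-(benzyloxy)-4a-bromo-4-oxo-5,7-bis(trimethylsilyloxy)-4a,8a-dihydro-4H-chromen-2-yl]phenyl 2,2,2-trichloroethyl sulfate (racemic, Br at C4a and H at C8a cis, formed in the flask) | O=C1C(OCc2ccccc2)=C(c2ccc(OS(=O)(=O)OCC(Cl)(Cl)Cl)c(OCc3ccccc3)c2)O[C@@H]2C=C(O[Si](C)(C)C)C=C(O[Si](C)(C)C)[C@]12Br | intermediate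
19 | 3,3'-di-O-benzyl-5,7-bis-O-(trimethylsilyl)quercetin 4'-(2,2,2-trichloroethyl sulfate) (formed in the flask) | O=c1c(OCc2ccccc2)c(-c2ccc(OS(=O)(=O)OCC(Cl)(Cl)Cl)c(OCc3ccccc3)c2)oc2cc(O[Si](C)(C)C)cc(O[Si](C)(C)C)c12 | intermediate
20 | 3,3'-di-O-benzylquercetin 4'-(2,2,2-trichloroethyl sulfate) | O=c1c(OCc2ccccc2)c(-c2ccc(OS(=O)(=O)OCC(Cl)(Cl)Cl)c(OCc3ccccc3)c2)oc2cc(O)cc(O)c12 | intermediate
21 | ammonium quercetin 4'-sulfate (formed in the flask) | [NH4+].O=c1c(O)c(-c2ccc(OS(=O)(=O)[O-])c(O)c2)oc2cc(O)cc(O)c12 | intermediate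
22 | quercetin 4'-(hydrogen sulfate), 2-hydroxy-4-(3,5,7-trihydroxy-4-oxo-4H-chromen-2-yl)phenyl hydrogen sulfate | O=c1c(O)c(-c2ccc(OS(=O)(=O)O)c(O)c2)oc2cc(O)cc(O)c12 | target

Total step count: 12. Longest linear sequence: 7 steps (steps 1, 2, 3, 6, 8, 11 and 12, from 1 to 22).

Steps most likely to fail

Step 11. The pyranone may resist cycloaddition up to the temperature at which the diene rearranges, the addition may stop at the Michael stage and open ring C, or HBr may fail to leave the cis-fused adduct. The fallback uses known reactions only, sets out from bromophenol 7 and chlorosulfate 11, and comes back to the route at ammonium salt 21. Phenol 7 is protected with MOMCl and i-Pr2NEt as 2-(benzyloxy)-4-bromo-1-(methoxymethoxy)benzene F1. Bromine–lithium exchange with n-BuLi in THF at −78 °C gives [3-(benzyloxy)-4-(methoxymethoxy)phenyl]lithium F2, which is formylated with DMF to 3-(benzyloxy)-4-(methoxymethoxy)benzaldehyde F3. Claisen–Schmidt condensation of F3 with commercial 1-[2,4-bis(benzyloxy)-6-hydroxyphenyl]ethanone (KOH, EtOH, rt) gives the chalcone (2E)-1-[2,4-bis(benzyloxy)-6-hydroxyphenyl]-3-[3-(benzyloxy)-4-(methoxymethoxy)phenyl]prop-2-en-1-one F4. Oxidative cyclisation with catalytic I2 in DMSO at 130 °C gives the flavone 5,7-bis(benzyloxy)-2-[3-(benzyloxy)-4-(methoxymethoxy)phenyl]-4H-chromen-4-one F5, and HCl in MeOH/THF at 50 °C completes removal of the MOM group to give 5,7-bis(benzyloxy)-2-[3-(benzyloxy)-4-hydroxyphenyl]-4H-chromen-4-one F6. Sulfation with 11 under the conditions of step 8 gives 2-(benzyloxy)-4-[5,7-bis(benzyloxy)-4-oxo-4H-chromen-2-yl]phenyl 2,2,2-trichloroethyl sulfate F7, in which the sulfate diester also protects O4'. Dimethyldioxirane in acetone/CH2Cl2 epoxidises C2=C3 to the racemic 2,3-epoxide of F7 F8, which opens with catalytic TsOH to the flavonol 2-(benzyloxy)-4-[5,7-bis(benzyloxy)-3-hydroxy-4-oxo-4H-chromen-2-yl]phenyl 2,2,2-trichloroethyl sulfate F9. The conditions of step 12 then cleave three benzyl ethers and the trichloroethyl group to give 21 and, after cation exchange, 22.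

Step 3. Bromine may attack C2 ipso and exchange iodine for bromine, or HBr may cleave the benzyl ether before the amine is added. The fallback postpones bromination until the iodine has been used; it sets out from iodide 3 and comes back at 12. Iodide 3 is coupled with boronate 8 under the conditions of step 6 to give 3-(benzyloxy)-2-[3-(benzyloxy)-4-hydroxyphenyl]-4H-pyran-4-one F10. Sulfation with 11 as in step 8 gives 2-(benzyloxy)-4-[3-(benzyloxy)-4-oxo-4H-pyran-2-yl]phenyl 2,2,2-trichloroethyl sulfate F11. Only then is Br2 added in CH2Cl2 at 0 °C to give 2-(benzyloxy)-4-[5-(benzyloxy)-2,3-dibromo-4-oxo-3,4-dihydro-2H-pyran-6-yl]phenyl 2,2,2-trichloroethyl sulfate F12, from which Et3N eliminates HBr to give 12. No iodine is left at that stage and ring B is deactivated by the sulfate diester and the pyranone, so bromine should add to the enol-ether-like C5=C6 bond first.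

Step 6. Phenoxide or hydroxide may displace the activated C2 iodide, aqueous base may open the pyranone, or palladium may also insert into the carbon–bromine bond. The fallback is a base-free Negishi coupling with the phenol protected; it sets out from bromophenol 7 and bromo iodide 5 and comes back at phenol 9. Phenol 7 is silylated (TBSCl, imidazole, DMF) to [2-(benzyloxy)-4-bromophenoxy](tert-butyl)dimethylsilane F13. n-BuLi in THF at −78 °C gives {3-(benzyloxy)-4-[(tert-butyldimethylsilyl)oxy]phenyl}lithium F14, and ZnCl2 converts it to {3-(benzyloxy)-4-[(tert-butyldimethylsilyl)oxy]phenyl}zinc chloride F15. Coupling with 5 (Pd(PPh3)4, THF, rt) at the carbon–iodine bond gives 3-(benzyloxy)-2-{3-(benzyloxy)-4-[(tert-butyldimethylsilyl)oxy]phenyl}-5-bromo-4H-pyran-4-one F16, and TBAF buffered with AcOH in THF at 0 °C frees phenol 9.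

Further compounds

F1 | step 11 | 2-(benzyloxy)-4-bromo-1-(methoxymethoxy)benzene | COCOc1ccc(Br)cc1OCc1ccccc1
F2 | step 11 | [3-(benzyloxy)-4-(methoxymethoxy)phenyl]lithium | [Li]c1ccc(OCOC)c(OCc2ccccc2)c1
F3 | step 11 | 3-(benzyloxy)-4-(methoxymethoxy)benzaldehyde | COCOc1ccc(C=O)cc1OCc1ccccc1
F4 | step 11 | (2E)-1-[2,4-bis(benzyloxy)-6-hydroxyphenyl]-3-[3-(benzyloxy)-4-(methoxymethoxy)phenyl]prop-2-en-1-one | COCOc1ccc(/C=C/C(=O)c2c(O)cc(OCc3ccccc3)cc2OCc2ccccc2)cc1OCc1ccccc1
F5 | step 11 | 5,7-bis(benzyloxy)-2-[3-(benzyloxy)-4-(methoxymethoxy)phenyl]-4H-chromen-4-one | COCOc1ccc(-c2cc(=O)c3c(OCc4ccccc4)cc(OCc4ccccc4)cc3o2)cc1OCc1ccccc1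
F6 | step 11 | 5,7-bis(benzyloxy)-2-[3-(benzyloxy)-4-hydroxyphenyl]-4H-chromen-4-one | Oc1ccc(-c2cc(=O)c3c(OCc4ccccc4)cc(OCc4ccccc4)cc3o2)cc1OCc1ccccc1
F7 | step 11 | 2-(benzyloxy)-4-[5,7-bis(benzyloxy)-4-oxo-4H-chromen-2-yl]phenyl 2,2,2-trichloroethyl sulfate | O=S(=O)(OCC(Cl)(Cl)Cl)Oc1ccc(-c2cc(=O)c3c(OCc4ccccc4)cc(OCc4ccccc4)cc3o2)cc1OCc1ccccc1
F8 | step 11 | 2,3-epoxide of F7 (racemic, oxirane cis-fused across C2–C3) | O=C1c2c(OCc3ccccc3)cc(OCc3ccccc3)cc2O[C@]2(c3ccc(OS(=O)(=O)OCC(Cl)(Cl)Cl)c(OCc4ccccc4)c3)O[C@H]12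
F9 | step 11 | 2-(benzyloxy)-4-[5,7-bis(benzyloxy)-3-hydroxy-4-oxo-4H-chromen-2-yl]phenyl 2,2,2-trichloroethyl sulfate | O=S(=O)(OCC(Cl)(Cl)Cl)Oc1ccc(-c2oc3cc(OCc4ccccc4)cc(OCc4ccccc4)c3c(=O)c2O)cc1OCc1ccccc1
F10 | step 3 | 3-(benzyloxy)-2-[3-(benzyloxy)-4-hydroxyphenyl]-4H-pyran-4-one | O=c1ccoc(-c2ccc(O)c(OCc3ccccc3)c2)c1OCc1ccccc1
F11 | step 3 | 2-(benzyloxy)-4-[3-(benzyloxy)-4-oxo-4H-pyran-2-yl]phenyl 2,2,2-trichloroethyl sulfate | O=c1ccoc(-c2ccc(OS(=O)(=O)OCC(Cl)(Cl)Cl)c(OCc3ccccc3)c2)c1OCc1ccccc1
F12 | step 3 | 2-(benzyloxy)-4-[5-(benzyloxy)-2,3-dibromo-4-oxo-3,4-dihydro-2H-pyran-6-yl]phenyl 2,2,2-trichloroethyl sulfate (racemic diastereomer mixture) | O=C1C(OCc2ccccc2)=C(c2ccc(OS(=O)(=O)OCC(Cl)(Cl)Cl)c(OCc3ccccc3)c2)OC(Br)C1Br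
F13 | step 6 | [2-(benzyloxy)-4-bromophenoxy](tert-butyl)dimethylsilane | CC(C)(C)[Si](C)(C)Oc1ccc(Br)cc1OCc1ccccc1
F14 | step 6 | {3-(benzyloxy)-4-[(tert-butyldimethylsilyl)oxy]phenyl}lithium | [Li]c1ccc(O[Si](C)(C)C(C)(C)C)c(OCc2ccccc2)c1
F15 | step 6 | {3-(benzyloxy)-4-[(tert-butyldimethylsilyl)oxy]phenyl}zinc chloride | Cl[Zn]c1ccc(O[Si](C)(C)C(C)(C)C)c(OCc2ccccc2)c1
F16 | step 6 | 3-(benzyloxy)-2-{3-(benzyloxy)-4-[(tert-butyldimethylsilyl)oxy]phenyl}-5-bromo-4H-pyran-4-one | O=c1c(Br)coc(-c2ccc(O[Si](C)(C)C(C)(C)C)c(OCc3ccccc3)c2)c1OCc1ccccc1
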